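Slowness is the trouble here: late in a run c(target), the target with its idle adduct and crystals counted in, moves only a few points in many hours, and two chemists read that drift differently.

| flask | starting material | remark | time |
|---|---|---|---|
| eta | 1 M | run made earlier |  |
| alpha | 2.2 M | run made earlier |  |
| violet | 1.5 M |  | 15 h |
| green | 1.5 M |  | 50 h |

| run | time / h | target / % | starting material / % |
|---|---|---|---|
| eta | 2.50 | 10.7 | 78.4 |
| eta | 8.00 | 24.4 | 51.9 |
| eta | 15.0 | 32.7 | 38.4 |
| eta | 20.0 | 35.7 | 32.2 |
| eta | 30.0 | 32.8 | 30.7 |
| alpha | 6.00 | 20.5 | 51.3 |
| alpha | 12.0 | 31.1 | 34.4 |
| alpha | 20.0 | 32.0 | 25.3 |
| alpha | 25.0 | 31.9 | 24.5 |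
| alpha | 30.0 | 30.9 | 23.1 |

(readings scatter by 1 percentage point)

- in percentages every species weighs as the starting material in it: one idle adduct or homo dimer counts as two
- for target the idle adduct and crystals are counted in
- as a solid, counted per litre of solution: crystals
- reactions considered so far: starting material <-> target; starting material <-> isomer of the product; starting material + target <-> idle adduct; 2 starting material -> homo dimer; crystals <-> target
- in an amount of target, one idle adduct counts as one target

1. the flask that ends with the higher amount of target, in percent of the starting material charged, or "neither" when 2 percentage points or less lies between them (violet / green / neither)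
2. final target, as a percentage of the starting material charged, in violet
3. final target, as a percentage of the starting material charged, in green

The first chemist holds a plateau view, with starting material and target in balance, first order each way. In the alpha run c(target) fell 1.1 percentage points from 20.0 h to 30.0 h. That is less than 1.4 points, the scatter of a difference of two readings. So she sees no fall, and she votes green for its longer time.

The second chemist calls target a kinetic product (kinetic against thermodynamic control). She compares gain and loss at one moment, then watches the comparison drift. Early in the eta run c(target) gained 14 points between 2.50 h and 8.00 h. From 20.0 h to 30.0 h it lost 2.9 points, more than that scatter. Over those hours of the eta run c(starting material) read 1.5 points lower too.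

Her measure is the sag: the points of target lost over the last 10.0 h of a run. As the mean of both runs it reads 2 points. The two runs read a mean of 33.9 % at 20.0 h. Carried on to 50 h, the sag gives 27.8 % for green.

The forecast, made from her side, says violet: 33 % (31 % to 35 %) in violet and 29.5 % (25.5 % to 33 %) in green. Its ground is this: “This suggests a slow irreversible drain through the homo dimer”. Its green stands higher than the sag's figure.

The flask gives 32.0 % in violet and 27.9 % in green, so violet ends higher, by 4.1 points, more than the margin of 2 points.

    starting material ⇌ target (K = 0.806, k = 0.0573 h⁻¹)
    starting material ⇌ isomer of the product (K = 6.20, k = 0.0156 h⁻¹)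
    starting material + target ⇌ idle adduct, settled at all times (K = 0.825 M⁻¹)
    2 starting material → homo dimer (k = 0.00758 M⁻¹ h⁻¹)
    crystals ⇌ target, rate k5*(cs5 - [target]) while solid is left; crystals form when [target] > cs5 (solubility = 1.30 M, k = 0.520 h⁻¹)

The plateau view has its region earlier: violet read at 6.00 h holds 22.1 % target, less than at 15 h, so waiting paid there. From 27.9 % in green at 50 h, one more span of 10.0 h should leave 25.9 % by the sag. Violet, of the same charge, left until 2.5 d holds 25.9 %.

The data were generated by integration on assumed constants.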